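Percent of the electrophile charged was the unit I counted in, and I followed one molecule of nucleophile to its fork. It can attack electrophile and become target, which sets an acid free, or it can catch such an acid and sit as protonated nucleophile.

all flasks: electrophile 0.26 M (fed, over 20 h)

| run | nucleophile | free base | remark | time |
|---|---|---|---|---|
| summer | 1 equiv | 1 equiv | run made earlier |  |
| spring | 1 equiv | 2.7 equiv | run made earlier |  |
| grey | 1.00 equiv | 3.40 equiv |  | 20 h |
| red | 1.00 equiv | 1.50 equiv |  | 20 h |
| blue | 1.00 equiv | 2.20 equiv |  | 20 h |

| run | time / h | electrophile / % | target / % |
|---|---|---|---|
| summer | 2.00 | 4.5 | 6.0 |
| summer | 4.00 | 7.2 | 13.0 |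
| summer | 6.00 | 8.3 | 20.1 |
| summer | 8.00 | 10.5 | 27.6 |
| summer | 10.0 | 13.1 | 34.3 |
| spring | 0.833 | 3.1 | 1.6 |
| spring | 2.50 | 6.1 | 6.8 |
| spring | 5.00 | 7.4 | 16.9 |
| spring | 8.00 | 10.7 | 27.5 |
| spring | 10.0 | 13.4 | 34.2 |

(standard deviation of a reading: 0.5 percentage points)

- a species is counted by the electrophile in it: one homo dimer or side product counts as two
- steps under discussion: acid set free + free base <-> salt of the base; nucleophile + acid set free <-> protonated nucleophile; 2 electrophile -> homo dimer; electrophile + nucleophile -> acid set free + target; electrophile + target -> side product
- percentages count the whole charge, also what has not yet gone in

- part of the electrophile that has reacted at the end, grey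
- part of the electrophile that has reacted at the end, red
- part of the electrophile that has reacted at the end, blue
- what raising the equivalents of free base from its lowest to its highest value here does to the part of the electrophile that has reacted (changes below 5 percentage points count as none) (it falls / it rises / no change)

Two counts were open. If free base takes the acid, each target costs one nucleophile, and target can reach the whole charge. If nucleophile takes the acid, each target costs two. I called the equivalents of nucleophile over two, 50.0%, the target mark.

The summer readings can judge between the counts. I divided the rise of target per hour by mean electrophile times mean free nucleophile, from 2.00 h to 4.00 h and then from 8.00 h to 10.0 h: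

one nucleophile per target: 0.661 /h, then 0.411 /h

two nucleophiles per target: 0.739 /h, then 0.745 /h

A true constant does not sag, so the first count cheats, while the second holds as a reading. The spring run agrees: with 2.7 equiv of free base against 1 equiv, it stood at 34.2% of target where summer stood at 34.3%.

So I took nucleophile as the limiting reagent. I expected the same end in the three new flasks: target near the mark, electrophile piling up, and the reacted part equal to target plus what strays to homo dimer and side product. That stray part read 2.60% by 10.0 h in summer.

The forecast put numbers on this: 68.5% for grey, 68% for red, 68% for blue, and no change, reasoning that “the released acid protonates the nucleophile, not the base”.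

    acid set free + free base ⇌ salt of the base (K = 3.01 /M, k = 0.113 /M/min)
    nucleophile + acid set free ⇌ protonated nucleophile, settled at all times (K = 4420 /M)
    2 electrophile → homo dimer (k = 0.00698 /M/min)
    electrophile + nucleophile → acid set free + target (k = 0.0506 /M/min)
    electrophile + target → side product (k = 0.00181 /M/min)

The flasks gave 67.8% for grey, 67.4% for red and 67.6% for blue, a spread of 0.36 percentage points, so the answer on free base is no change, and the base step makes no difference. Red's target ended at 47.6%, under the mark. Red's reacted part stood short through the slow addition and the time given acting together: without the slow addition it reaches 89.9%, and left ten times as long 99.7%. The binding of nucleophile to acid is part of the reason: without it red reaches 83.6%, which closes half of what is missing. Grey's answer has moved by 5 points at 1.24 equiv of nucleophile. With 0.250 equiv of nucleophile, otherwise like red, the mark falls to 12.5%, and that flask ended with 12.7% of target.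

The runs come from a simulation with made-up constants; the scatter is artificial.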